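Readings and results are simulated with made-up constants; noise was put on by code.

Monday's run and Thursday's run stood at the same temperature, 14 °C, and both have a last reading at 80.0 min, so these two readings can be compared on one clock without drawing a slope.

| flask | substrate | free enzyme | temperature | remark | time |
|---|---|---|---|---|---|
| Monday's | 0.059 M | 0.1 mol% | 14 °C | run made earlier |  |
| Tuesday's | 0.55 M | 0.1 mol% | 31 °C | run made earlier |  |
| Thursday's | 0.10 M | 0.067 mol% | 14 °C | run made earlier |  |
| larch | 0.40 M | 0.025 mol% | 37 °C |  | 50 min |
| ash | 0.30 M | 0.1 mol% | 22 °C |  | 50 min |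
| cedar | 0.050 M | 0.1 mol% | 37 °C |  | 50 min |
| elm | 0.10 M | 0.1 mol% | 37 °C |  | 50 min |
| birch | 0.15 M | 0.1 mol% | 37 °C |  | 50 min |
| alder | 0.15 M | 0.15 mol% | 7 °C |  | 50 min |

- Monday's (time / min: product / %, substrate / %): 5.00: 0, 98.8; 15.0: 1.3, 98.4; 25.0: 3.4, 98.0; 50.0: 5.1, 95.1; 60.0: 5.7, 94.4; 80.0: 8.1, 92.2
- Tuesday's (time / min: product / %, substrate / %): 4.00: 2.7, 97.6; 8.00: 5.7, 95.1; 12.0: 6.3, 92.6; 15.0: 9.0, 90.7; 20.0: 12.7, 87.1; 25.0: 15.8, 84.4
- Thursday's (time / min: product / %, substrate / %): 6.00: 1.0, 98.9; 20.0: 1.7, 98.2; 40.0: 2.9, 96.3; 60.0: 4.1, 94.7; 80.0: 6.7, 93.3

(standard deviation of a reading: 0.5 percentage points)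

- the numbers in the tables scatter by 0.5 percentage points (one standard deviation)
- a reading or a percentage of product counts all its forms, free or not

- the flasks put in order of amount of product, in percent of the substrate charged, best first, at 50 min (larch / ash / cedar / elm / birch / alder)
- the amount of product, in percent of the substrate charged of the flask you put first, at 50 min
- the amount of product, in percent of the substrate charged of the flask you put last, at 50 min

*What do you divide by what?* Product in percent of the substrate charged, divided by enzyme in mol% of that same substrate, counts moles of product per mole of enzyme charged, and two such counts taken at one clock give the ratio of two mean rates per enzyme, so time drops out. Thursday's over Monday's gives 1.23, and this turnover ratio G, product over loading in one flask divided by product over loading in another at the same time, is what I carry; its two parts are turnover numbers.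

*What does it say?* Substrate rose by a factor of 1.69 while turnover rose by the smaller factor G, so more substrate buys more turnover, but less than in proportion.

*Each reading scatters by 0.5 percentage points, and the loading changed as well, so what is that worth?* It is a rough reading, and no run changes the loading by itself, so it is my assumption that product follows the loading in proportion. That assumption says G should stand near 1 between two flasks of equal substrate and temperature, for as long as their enzyme stays at work.

*What do you commit to?* Elm and cedar share loading and temperature, and elm has twice the substrate, so I expect elm above cedar by a G of about that size. G gives no absolute figure at 37 °C.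

The forecast, by “Integrating Michaelis–Menten to 50 min”, gives the order birch > elm > cedar > ash > larch > alder, with birch at 46% (range 33% to 58%) and alder at 4.2% (range 3% to 5.5%).

The flasks give birch > elm > cedar > ash > larch > alder, which is the forecast's order. Alder has 5.94%, and birch has 33.2%, which is 13 points below the forecast's figure, while elm stands over cedar by 1.32. At 50.0 min birch holds 72.8% of its catalyst as free enzyme, 25.2% as idle complex and 2.02% as unfolded enzyme.

    free enzyme → unfolded enzyme (k = 4.50 × 10⁻⁴ min⁻¹, Ea = 283 kJ mol⁻¹)
    substrate + free enzyme → product + free enzyme, rate k2*[substrate]*[free enzyme]/(1 + ([substrate]/Km2)) (0.0570 M, k = 190 M⁻¹ min⁻¹, Ea = 55.0 kJ mol⁻¹)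
    free enzyme + product ⇌ idle complex (K = 110 M⁻¹, k = 0.230 M⁻¹ min⁻¹, Ea = 79.0 kJ mol⁻¹, ΔH = −44.0 kJ mol⁻¹)
    (constants at 37 °C)

A further flask, like alder but charged with 0.09 mol% of free enzyme instead of 0.15 mol%, gave 3.58% at 50 min against alder's 5.94%. With substrate and temperature held, G of that flask over alder is 1.00, which is smaller than the 1.23 of Thursday's over Monday's, where substrate had changed. At that time alder still holds 99.8% of its catalyst as free enzyme, and the further flask holds 99.9%.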